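**Retrosynthetic overview**
- The target is opened to an acyclic hydroxy-β-diketone acetal. One acid operation closes the dihydrofuran ring B (O1–C7a enol ether) and the cyclohexadienone ring A (C3a=C4 vinylogous aldol condensation) together, as the last step.
- The open chain comes from a C7–C7a Claisen acylation of the only enolate of an α-quaternary methoxymethyl ketone with a trans-γ-lactone, which acts as a ring-opening acyl donor.
- The ketone (C5 stereocentre) comes from a palladium-catalysed decarboxylative asymmetric allylation of an enol carbonate made from 1,3-dimethoxyacetone and methyl formate.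
- The lactone (C2 and C3 stereocentres) comes from a ruthenium-catalysed cycloisomerisation–oxidation of an anti-homopropargylic alcohol, itself made by Marshall propargylation of 3,4,5-trimethoxybenzaldehyde.
- Ring order: the aryl ring is bought; rings A and B of the core are both formed in the final step.

Atom labels: the benzofuran numbering of the target (O1, C2, C3, C3a, C4, C5, C6, C7, C7a) is used for the corresponding atoms of all intermediates.

Assumption: the (R)-mesylate is taken to give the (1S,2S)-alcohol (anti SN2′ oxidative addition, retentive transmetalation, cyclic SE2′ addition); if this sense proves opposite, the commercial antipode is used. Which of the two commercial antipodes of the DACH-phenyl Trost ligand gives the (R)-aldehyde is not assigned in advance.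

**Step 1**
Reactants: 1 (R)-but-3-yn-2-ol
Product: 2 (R)-but-3-yn-2-yl methanesulfonate
Conditions: MsCl (1.2 equiv), Et3N (1.5 equiv), CH2Cl2, −78 → 0 °C
Reagents that add atoms: methanesulfonyl chloride, CS(=O)(=O)Cl
Why: O-sulfonylation of the secondary alcohol does not touch the stereocentre, so the (R) configuration of 1 is carried unchanged into the propargylic electrophile.

**Step 2**
Reactants: 2 (R)-but-3-yn-2-yl methanesulfonate; 3 3,4,5-trimethoxybenzaldehyde
Product: 4 (1S,2S)-2-methyl-1-(3,4,5-trimethoxyphenyl)but-3-yn-1-ol (anti)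
Conditions: Pd(OAc)2 (5 mol%), PPh3 (5 mol%), Et2Zn (3 equiv), THF, −78 → −20 °C; aq. NH4Cl
Reagents that add atoms: none
Why: Marshall propargylation, in which zerovalent palladium opens 2 by anti SN2′ attack to an allenylpalladium that is transmetalated to an allenylzinc and adds to 3 through a cyclic SE2′ transition state, so that the mesylate stereocentre fixes the methyl-bearing carbon (future C3, S) and the chair-like transition state places hydroxyl anti to methyl (future C2, S).

**Step 3**
Reactants: 4 (1S,2S)-2-methyl-1-(3,4,5-trimethoxyphenyl)but-3-yn-1-ol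
Product: 5 (4S,5S)-4-methyl-5-(3,4,5-trimethoxyphenyl)oxolan-2-one (trans lactone)
Conditions: RuCl(C5H5)(C8H12) (7 mol%), P(2-furyl)3 (21 mol%), N-hydroxysuccinimide (1.5 equiv), Bu4NBr (20 mol%), NaHCO3 (1 equiv), DMF–H2O, 95 °C
Reagents that add atoms: N-hydroxysuccinimide, ON1C(=O)CCC1=O
Why: Trost cycloisomerisation–oxidation, in which the terminal alkyne forms a ruthenium vinylidene that the hydroxyl traps as a cyclic oxacarbene and the N–O reagent oxidises to the γ-lactone, with neither stereocentre involved, so the anti alcohol gives the trans lactone.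

**Step 4**
Reactants: 6 1,3-dimethoxypropan-2-one
Product: 8 2,4-dimethoxy-3-oxobut-1-en-1-yl prop-2-en-1-yl carbonate (E/Z mixture), via sodium enolate 7 (not isolated)
Conditions: NaH (1.05 equiv), HCO2Me (3 equiv), THF, 0 → 23 °C; then ClCO2CH2CH=CH2 (1.1 equiv), 0 °C
Reagents that add atoms: methyl formate, COC=O; allyl chloroformate, C=CCOC(Cl)=O
Why: crossed Claisen formylation of the symmetrical ketone gives a single stabilised enolate that the hard chloroformate acylates on oxygen, no stereocentre is formed, and either O-acylated regioisomer would ionise to the same enolate in the next step.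

**Step 5**
Reactants: 8 2,4-dimethoxy-3-oxobut-1-en-1-yl prop-2-en-1-yl carbonate
Product: 9 (2R)-2,4-dimethoxy-3-oxo-2-(prop-2-en-1-yl)butanal
Conditions: Pd2(dba)3·CHCl3 (2.5 mol%), DACH-phenyl Trost ligand (5.5 mol%) in the antipode that leads to the (R)-aldehyde, 1,4-dioxane, 23 °C
Reagents that add atoms: none
Why: Tsuji–Trost decarboxylative asymmetric allylic alkylation, in which ionisation and loss of CO2 give a π-allylpalladium/β-ketoaldehyde enolate ion pair that recombines at the central carbon inside the chiral pocket of the ligand, which selects one enolate face and so sets the quaternary C5 stereocentre as (R), by analogy with the known allylation of enol carbonates to α-tertiary alkoxy aldehydes.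

**Step 6**
Reactants: 9 (2R)-2,4-dimethoxy-3-oxo-2-(prop-2-en-1-yl)butanal
Product: 10 (3R)-3-(dimethoxymethyl)-1,3-dimethoxyhex-5-en-2-one
Conditions: HC(OMe)3 (3 equiv), MeOH, pyridinium p-toluenesulfonate (5 mol%), 0 → 23 °C
Reagents that add atoms: trimethyl orthoformate, COC(OC)OC
Why: acid-catalysed acetalisation is much faster at the aldehyde than at the hindered ketone next to the quaternary carbon, and that quaternary stereocentre cannot epimerise.

**Step 7**
Reactants: 10 (3R)-3-(dimethoxymethyl)-1,3-dimethoxyhex-5-en-2-one; 5 (4S,5S)-4-methyl-5-(3,4,5-trimethoxyphenyl)oxolan-2-one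
Product: 11 (1S,2S,7R)-7-(dimethoxymethyl)-1-hydroxy-5,7-dimethoxy-2-methyl-1-(3,4,5-trimethoxyphenyl)dec-9-ene-4,6-dione (open-chain, enolised β-diketone, used crude)
Conditions: LiN(iPr)2 (1.15 equiv), 10 (1.15 equiv), THF, −78 °C; then 5 (1.0 equiv), −78 → 0 °C; AcOH, −78 °C
Reagents that add atoms: none
Why: Claisen C-acylation, in which ketone 10 has only one enolisable position (C7, the other α-carbon being quaternary), its lithium enolate opens the lactone carbonyl and the alkoxide set free deprotonates the new β-diketone to make the acylation irreversible, while no existing stereocentre is touched and the new enolisable C7 centre is lost in step 8.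

**Step 8**
Reactants: 11 (1S,2S,7R)-7-(dimethoxymethyl)-1-hydroxy-5,7-dimethoxy-2-methyl-1-(3,4,5-trimethoxyphenyl)dec-9-ene-4,6-dione
Product: 12 (2S,3S,5R)-5,7-dimethoxy-3-methyl-5-(prop-2-en-1-yl)-2-(3,4,5-trimethoxyphenyl)-3,5-dihydro-1-benzofuran-6(2H)-one
Conditions: TsOH·H2O (0.2 equiv), toluene, 23 → 50 °C
Reagents that add atoms: none
Why: acid-triggered double cyclodehydration, in which the C2 hydroxyl adds to the C7a carbonyl and loses water to give the five-membered vinylogous ester (ring B), whose γ-carbon C3a then attacks the oxocarbenium ion from the acetal in a six-ring vinylogous aldol condensation (ring A) that ends with loss of methanol to the fully conjugated dienone, the three stereocentres being carried unchanged from 5 and 10 (any ionisation at benzylic C2 recloses to the more stable 2,3-trans ring).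

**Compound list**
1 | (R)-but-3-yn-2-ol | C[C@@H](O)C#C | starting material
2 | (R)-but-3-yn-2-yl methanesulfonate | C[C@@H](OS(C)(=O)=O)C#C | intermediate
3 | 3,4,5-trimethoxybenzaldehyde | O=Cc1cc(OC)c(OC)c(OC)c1 | starting material
4 | (1S,2S)-2-methyl-1-(3,4,5-trimethoxyphenyl)but-3-yn-1-ol | O[C@H](c1cc(OC)c(OC)c(OC)c1)[C@H](C#C)C | intermediate
5 | (4S,5S)-4-methyl-5-(3,4,5-trimethoxyphenyl)oxolan-2-one | O=C1C[C@H](C)[C@@H](c2cc(OC)c(OC)c(OC)c2)O1 | intermediate
6 | 1,3-dimethoxypropan-2-one | COCC(=O)COC | starting material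
7 | sodium 2,4-dimethoxy-3-oxobut-1-en-1-olate | COCC(=O)C(OC)=C[O-].[Na+] | intermediate
8 | 2,4-dimethoxy-3-oxobut-1-en-1-yl prop-2-en-1-yl carbonate | C=CCOC(=O)OC=C(OC)C(=O)COC | intermediate
9 | (2R)-2,4-dimethoxy-3-oxo-2-(prop-2-en-1-yl)butanal | COCC(=O)[C@@](OC)(CC=C)C=O | intermediate
10 | (3R)-3-(dimethoxymethyl)-1,3-dimethoxyhex-5-en-2-one | COCC(=O)[C@@](OC)(CC=C)C(OC)OC | intermediate
11 | (1S,2S,7R)-7-(dimethoxymethyl)-1-hydroxy-5,7-dimethoxy-2-methyl-1-(3,4,5-trimethoxyphenyl)dec-9-ene-4,6-dione | O[C@H](c1cc(OC)c(OC)c(OC)c1)[C@@H](C)CC(=O)C(OC)C(=O)[C@@](OC)(CC=C)C(OC)OC | intermediate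
12 | (2S,3S,5R)-5,7-dimethoxy-3-methyl-5-(prop-2-en-1-yl)-2-(3,4,5-trimethoxyphenyl)-3,5-dihydro-1-benzofuran-6(2H)-one | C=CC[C@@]1(OC)C=C2C(=C(OC)C1=O)O[C@H](c1cc(OC)c(OC)c(OC)c1)[C@H]2C | target

**Step count**
Total steps: 8. Longest linear sequence: 5 (steps 4–5–6–7–8, or 1–2–3–7–8).

**Three steps most likely to fail**

Step 5 (enantioselectivity of the allylation with a fully stabilised, acyclic enolate is not assured). The fallback replaces catalyst control by separation of diastereomers. It sets out from 8: Pd(PPh3)4 in THF gives racemic 2,4-dimethoxy-3-oxo-2-(prop-2-en-1-yl)butanal F1, and acetalisation as in step 6 gives racemic 3-(dimethoxymethyl)-1,3-dimethoxyhex-5-en-2-one F2. Acylation of its enolate with enantiopure lactone 5 as in step 7 gives the diketone as a mixture of epimers at the quaternary carbon F3. The acid cascade of step 8 then gives 12 together with its C5 epimer, (2S,3S,5S)-5-epi-12 F4. These are diastereomers and are separated on silica, so the route is rejoined at 12.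

Step 7 (a γ-lactone is a sluggish acyl donor for a ketone enolate and the tetrahedral adduct can revert). The fallback uses an acyclic, O-protected Weinreb amide in place of the lactone. It sets out from 5: AlMe3 and MeNH(OMe)·HCl in CH2Cl2 open the lactone to (3S,4S)-4-hydroxy-N-methoxy-N,3-dimethyl-4-(3,4,5-trimethoxyphenyl)butanamide F5, and TESCl with imidazole gives its triethylsilyl ether F6. The lithium enolate of 10 is acylated by F6 through a stable chelate to give the O-triethylsilyl ether of 11 F7. Under the acid of step 8 the silyl group is lost and both rings close, so the route is rejoined at 12.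

Step 8 (the one-pot cascade may stall after ring B, or the acetal may ionise too slowly). The fallback closes ring A first by a directed Mukaiyama reaction. It sets out from 11: TMSOTf and Et3N in CH2Cl2 at 0 °C give the tris(trimethylsilyl) derivative F8 (silylated carbinol plus a 1,3-bis(silyloxy)diene whose only possible terminus is C3a). Catalytic TMSOTf at −78 °C makes that diene terminus add to the acetal oxocarbenium ion; aqueous work-up gives (6R)-4-[(1S,2S)-1-hydroxy-1-(3,4,5-trimethoxyphenyl)propan-2-yl]-2,5,6-trimethoxy-6-(prop-2-en-1-yl)cyclohexane-1,3-dione F9, with ring A closed alone. TsOH in toluene then eliminates methanol (C3a=C4) and closes ring B, so the route is rejoined at 12.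

**Further compounds**
F1 | step 5 | rac-2,4-dimethoxy-3-oxo-2-(prop-2-en-1-yl)butanal | COCC(=O)C(OC)(CC=C)C=O
F2 | step 5 | rac-3-(dimethoxymethyl)-1,3-dimethoxyhex-5-en-2-one | COCC(=O)C(OC)(CC=C)C(OC)OC
F3 | step 5 | (1S,2S)-7-(dimethoxymethyl)-1-hydroxy-5,7-dimethoxy-2-methyl-1-(3,4,5-trimethoxyphenyl)dec-9-ene-4,6-dione, mixture of epimers at the quaternary carbon | O[C@H](c1cc(OC)c(OC)c(OC)c1)[C@@H](C)CC(=O)C(OC)C(=O)C(OC)(CC=C)C(OC)OC
F4 | step 5 | (2S,3S,5S)-5,7-dimethoxy-3-methyl-5-(prop-2-en-1-yl)-2-(3,4,5-trimethoxyphenyl)-3,5-dihydro-1-benzofuran-6(2H)-one | C=CC[C@]1(OC)C=C2C(=C(OC)C1=O)O[C@H](c1cc(OC)c(OC)c(OC)c1)[C@H]2C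
F5 | step 7 | (3S,4S)-4-hydroxy-N-methoxy-N,3-dimethyl-4-(3,4,5-trimethoxyphenyl)butanamide | O[C@H](c1cc(OC)c(OC)c(OC)c1)[C@@H](C)CC(=O)N(C)OC
F6 | step 7 | (3S,4S)-N-methoxy-N,3-dimethyl-4-(triethylsilyloxy)-4-(3,4,5-trimethoxyphenyl)butanamide | CC[Si](CC)(CC)O[C@H](c1cc(OC)c(OC)c(OC)c1)[C@@H](C)CC(=O)N(C)OC
F7 | step 7 | (1S,2S,7R)-7-(dimethoxymethyl)-5,7-dimethoxy-2-methyl-1-(triethylsilyloxy)-1-(3,4,5-trimethoxyphenyl)dec-9-ene-4,6-dione | CC[Si](CC)(CC)O[C@H](c1cc(OC)c(OC)c(OC)c1)[C@@H](C)CC(=O)C(OC)C(=O)[C@@](OC)(CC=C)C(OC)OC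
F8 | step 8 | tris(trimethylsilyl) derivative of 11 (1-O-silyl ether, 4,6-bis(silyloxy)-3,5-diene) | C[Si](C)(C)O[C@H](c1cc(OC)c(OC)c(OC)c1)[C@@H](C)C=C(O[Si](C)(C)C)C(OC)=C(O[Si](C)(C)C)[C@@](OC)(CC=C)C(OC)OC
F9 | step 8 | (6R)-4-[(1S,2S)-1-hydroxy-1-(3,4,5-trimethoxyphenyl)propan-2-yl]-2,5,6-trimethoxy-6-(prop-2-en-1-yl)cyclohexane-1,3-dione | O[C@H](c1cc(OC)c(OC)c(OC)c1)[C@@H](C)C1C(OC)[C@](OC)(CC=C)C(=O)C(OC)C1=O
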